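**Plan**

Numbering: ring A = cyclopentane C1(OH)(CH2OAc)–C2(H, ring B)–C3H2–C4(H, dienyl)–C5H2; ring B = cyclopentenone C1'(H)–C2'(=O)–C3'=C4'–C5'(H)(CH3).
Retrosynthetic cuts: the acetate; ring B at C3'=C4' (RCM) and C2'–C3' (vinyl ketone); C1'–C5' (Ireland–Claisen of a crotyl ester); ring A at C1–C2 (ketyl–olefin cyclisation of an open-chain keto enoate); C2=C1' (HWE); C1–CH2O (alkoxymethyllithium on a δ-lactone); C4–alkenyl (Rh conjugate addition).
Forward order: Z-alkenyl iodide → C4 lactone → acyclic keto enoate → ring A → Claisen → ring B closed last, then deprotection and acetylation.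
Stereochemistry: the Z-olefin comes from trans-hydroalumination/iodination; C4 from (S)-BINAP–Rh; C1 and C2 from C4 in the SmI2 cyclisation; C1' and C5' from the chair Ireland–Claisen, with its face set by C2.
Enabling feature: the γ-hydroxy ketone array HO–C1–C2–C1'–C2'=O, with C1 a ring carbinol, is the retron of a ketyl–olefin coupling; C1/C2/C4 of ring A are positions 1/5/3 of a hex-5-enyl radical, whose chair closure should give the all-cis carbon substituents with OH trans.

Key step: step 10

Remark: Grignard reagents, SmI2 and other simple reagents are taken as commercial. Compound 14 is drawn as the open hydroxy ketone, which equilibrates with its cyclic hemiketal. The CIP label of the alkenyl metal species 7 and 8 is formally E, although the olefin geometry of iodide 5 is retained.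

Step 1
Reactants: 1 but-2-yn-1-ol
Product: 3 (Z)-3-iodobut-2-en-1-ol, via cyclic alkenylalanate 2 (not isolated)
Conditions: Red-Al, THF, 0 °C to rt; then I2, THF, −78 °C; aq. Rochelle salt
Reagents that add atoms: iodine, II
Why: Hydroxyl-directed trans-hydroalumination of the propargylic alcohol puts aluminium on C3 in a five-membered alanate, and iodinolysis with retention should give the vinyl iodide with I cis to CH2OH, which fixes the later Z-trisubstituted olefin (hydroalumination–iodination of propargylic alcohols).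

Step 2
Reactants: 3 (Z)-3-iodobut-2-en-1-ol
Product: 4 (Z)-1-bromo-3-iodobut-2-ene
Conditions: CBr4, PPh3, CH2Cl2, 0 °C
Reagents that add atoms: carbon tetrabromide, BrC(Br)(Br)Br
Why: Appel bromination of a primary allylic alcohol should leave the vinyl iodide geometry untouched.

Step 3
Reactants: 4 (Z)-1-bromo-3-iodobut-2-ene
Product: 5 (Z)-2-iodo-6-methylhepta-2,5-diene
Conditions: (2-methylprop-1-en-1-yl)magnesium bromide, CuI (5 mol%), THF, −30 °C
Reagents that add atoms: (2-methylprop-1-en-1-yl)magnesium bromide, CC(C)=C[Mg]Br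
Why: Copper-catalysed SN2 coupling of an alkenyl Grignard reagent with the primary allylic bromide should be much faster than any reaction at the vinyl iodide and gives the skipped diene.

Step 4
Reactants: 5 (Z)-2-iodo-6-methylhepta-2,5-diene, 6 5,6-dihydro-2H-pyran-2-one
Product: 9 (S)-4-[(Z)-6-methylhepta-2,5-dien-2-yl]oxan-2-one, via alkenyllithium 7 (not isolated), via lithium alkenyltrimethoxyborate 8 (not isolated)
Conditions: t-BuLi (2 equiv), Et2O, −78 °C; B(OMe)3, −78 °C to rt; then 6, Rh(acac)(C2H4)2 (3 mol%), (S)-BINAP, dioxane/H2O, 100 °C (borate 2.5 equiv per 6)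
Reagents that add atoms: none
Why: Iodine–lithium exchange and borylation proceed with retention, and the Rh(I)/BINAP-catalysed asymmetric 1,4-addition of the alkenylborate to the unsaturated lactone (Hayashi–Miyaura reaction) should set C4 under ligand control, (S)-BINAP being the enantiomer expected from the model for cyclic enones to give the S centre.

Step 5
Reactants: 10 tributyl(iodomethyl)stannane, 11 (4-methoxyphenyl)methanol
Product: 12 tributyl{[(4-methoxybenzyl)oxy]methyl}stannane
Conditions: NaH, THF/DMF, 0 °C to rt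
Reagents that add atoms: none
Why: Williamson etherification of the primary iodide by the benzylic alkoxide should give the alkoxymethyl stannane.

Step 6
Reactants: 9 (S)-4-[(Z)-6-methylhepta-2,5-dien-2-yl]oxan-2-one, 12 tributyl{[(4-methoxybenzyl)oxy]methyl}stannane
Product: 14 (S)-6-hydroxy-1-[(4-methoxybenzyl)oxy]-4-[(Z)-6-methylhepta-2,5-dien-2-yl]hexan-2-one, via alkoxymethyllithium 13 (not isolated)
Conditions: 12, n-BuLi, THF, −78 °C; then 9, −78 °C; H2O
Reagents that add atoms: none
Why: Tin–lithium exchange gives the α-alkoxymethyllithium, which should add once to the δ-lactone because the lithium hemiketal alkoxide is stable at −78 °C; this installs the CH2O carbon on the future C1.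

Step 7
Reactants: 14 (S)-6-hydroxy-1-[(4-methoxybenzyl)oxy]-4-[(Z)-6-methylhepta-2,5-dien-2-yl]hexan-2-one
Product: 15 (S)-6-[(4-methoxybenzyl)oxy]-3-[(Z)-6-methylhepta-2,5-dien-2-yl]-5-oxohexanal
Conditions: TEMPO (10 mol%), PhI(OAc)2, CH2Cl2, rt
Reagents that add atoms: none
Why: TEMPO/PhI(OAc)2 oxidises only the primary alcohol of the open form (the tertiary hemiketal carbon has no hydrogen) and should spare the olefins and the PMB ether.

Step 8
Reactants: 16 2-(diethoxyphosphoryl)acetic acid, 17 (E)-but-2-en-1-ol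
Product: 18 (E)-but-2-en-1-yl 2-(diethoxyphosphoryl)acetate
Conditions: DCC, DMAP (cat.), CH2Cl2, 0 °C to rt
Reagents that add atoms: none
Why: Steglich esterification should give the crotyl phosphonoacetate, which carries the allyl unit for the later Claisen step.

Step 9
Reactants: 15 (S)-6-[(4-methoxybenzyl)oxy]-3-[(Z)-6-methylhepta-2,5-dien-2-yl]-5-oxohexanal, 18 (E)-but-2-en-1-yl 2-(diethoxyphosphoryl)acetate
Product: 19 (E)-but-2-en-1-yl (2E,5S)-8-[(4-methoxybenzyl)oxy]-5-[(Z)-6-methylhepta-2,5-dien-2-yl]-7-oxooct-2-enoate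
Conditions: LiCl, i-Pr2NEt, MeCN, 0 °C to rt
Reagents that add atoms: none
Why: Horner–Wadsworth–Emmons olefination under Masamune–Roush conditions should react at the aldehyde in preference to the ketone and is mild enough to avoid aldol side reactions; the E/Z ratio does not matter for step 10.

Step 10
Reactants: 19 (E)-but-2-en-1-yl (2E,5S)-8-[(4-methoxybenzyl)oxy]-5-[(Z)-6-methylhepta-2,5-dien-2-yl]-7-oxooct-2-enoate
Product: 20 (E)-but-2-en-1-yl 2-[(1S,2R,4S)-2-hydroxy-2-{[(4-methoxybenzyl)oxy]methyl}-4-[(Z)-6-methylhepta-2,5-dien-2-yl]cyclopentyl]acetate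
Conditions: SmI2 (2.2 equiv, slow addition), t-BuOH (2.2 equiv), THF, −78 °C
Reagents that add atoms: none
Why: SmI2 reduces the ketone to a samarium(III) ketyl that adds to the β-carbon of the enoate, and a second electron gives a samarium enolate that t-BuOH protonates; this is the ketyl–olefin reductive cyclisation known for keto enoates. Ring A closes in the 5-exo-trig mode through a chair-like transition state. At C1 the Sm–O ketyl oxygen lies anti to the enoate arm to avoid electrostatic repulsion, so OH should end trans to CH2CO2R and the CH2OPMB group cis to it. At C2 the C4 substituent takes a pseudo-equatorial site of the chair (the 3-substituted hex-5-enyl radical preference), which should put the new C2 arm cis to the dienyl chain. The step needs ring closure to outrun reductive loss of the α-alkoxy group, which slow addition of SmI2 at −78 °C without HMPA should secure by keeping the second electron transfer slower than cyclisation. The step is also convergent, since both olefin isomers of 19 pass through the same radical.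

Step 11
Reactants: 20 (E)-but-2-en-1-yl 2-[(1S,2R,4S)-2-hydroxy-2-{[(4-methoxybenzyl)oxy]methyl}-4-[(Z)-6-methylhepta-2,5-dien-2-yl]cyclopentyl]acetate
Product: 23 (2S,3R)-2-[(1S,2R,4S)-2-hydroxy-2-{[(4-methoxybenzyl)oxy]methyl}-4-[(Z)-6-methylhepta-2,5-dien-2-yl]cyclopentyl]-3-methylpent-4-enoic acid, via bis-silyl ketene acetal 21 (not isolated), via rearranged silyl ester 22 (not isolated)
Conditions: LDA (2.3 equiv), THF, −78 °C; TMSCl (3 equiv), −78 to 50 °C; then 1 M HCl, THF
Reagents that add atoms: none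
Why: In the Ireland–Claisen rearrangement the (E)-silyl ketene acetal formed with LDA in THF and the (E)-crotyl group react through a chair to give the 2,3-anti acid, which corresponds to the cis C1'/C5' pair of ring B; allylic 1,3-strain should hold the C2–H in the ketene acetal plane so that the crotyl unit adds anti to the fully substituted C1, giving C1' and C5' in the required sense.

Step 12
Reactants: 23 (2S,3R)-2-[(1S,2R,4S)-2-hydroxy-2-{[(4-methoxybenzyl)oxy]methyl}-4-[(Z)-6-methylhepta-2,5-dien-2-yl]cyclopentyl]-3-methylpent-4-enoic acid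
Product: 24 (2S,3R)-2-[(1S,2R,4S)-2-hydroxy-2-{[(4-methoxybenzyl)oxy]methyl}-4-[(Z)-6-methylhepta-2,5-dien-2-yl]cyclopentyl]-N-methoxy-N,3-dimethylpent-4-enamide
Conditions: MeNHOMe·HCl, EDC·HCl, HOBt (cat.), N-methylmorpholine, CH2Cl2, 0 °C to rt
Reagents that add atoms: N,O-dimethylhydroxylamine hydrochloride, CNOC.Cl
Why: Carbodiimide coupling to the Weinreb amide should proceed without touching the hindered tertiary alcohol and under conditions too mild to epimerise C1'.

Step 13
Reactants: 24 (2S,3R)-2-[(1S,2R,4S)-2-hydroxy-2-{[(4-methoxybenzyl)oxy]methyl}-4-[(Z)-6-methylhepta-2,5-dien-2-yl]cyclopentyl]-N-methoxy-N,3-dimethylpent-4-enamide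
Product: 25 (4S,5R)-4-[(1S,2R,4S)-2-hydroxy-2-{[(4-methoxybenzyl)oxy]methyl}-4-[(Z)-6-methylhepta-2,5-dien-2-yl]cyclopentyl]-5-methylhepta-1,6-dien-3-one
Conditions: CH2=CHMgBr (3.5 equiv), THF, −20 to 0 °C; inverse quench into cold 1 M HCl
Reagents that add atoms: vinylmagnesium bromide, C=C[Mg]Br
Why: Weinreb ketone synthesis stops at the chelated tetrahedral intermediate (one equivalent of Grignard reagent is spent on the tertiary OH), and the cold acidic quench should release the vinyl ketone without amine conjugate addition or epimerisation.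

Step 14
Reactants: 25 (4S,5R)-4-[(1S,2R,4S)-2-hydroxy-2-{[(4-methoxybenzyl)oxy]methyl}-4-[(Z)-6-methylhepta-2,5-dien-2-yl]cyclopentyl]-5-methylhepta-1,6-dien-3-one
Product: 26 (4R,5S)-5-[(1S,2R,4S)-2-hydroxy-2-{[(4-methoxybenzyl)oxy]methyl}-4-[(Z)-6-methylhepta-2,5-dien-2-yl]cyclopentyl]-4-methylcyclopent-2-en-1-one
Conditions: Grubbs II (5 mol%), CH2Cl2, 40 °C
Reagents that add atoms: none
Why: Ring-closing metathesis of the 1,6-dien-3-one should close ring B at C3'=C4' under neutral conditions, so the epimerisable cis-4,5-disubstituted enone is not exposed to base, and the trisubstituted side-chain olefins should not take part.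

Step 15
Reactants: 26 (4R,5S)-5-[(1S,2R,4S)-2-hydroxy-2-{[(4-methoxybenzyl)oxy]methyl}-4-[(Z)-6-methylhepta-2,5-dien-2-yl]cyclopentyl]-4-methylcyclopent-2-en-1-one
Product: 27 (4R,5S)-5-[(1S,2R,4S)-2-hydroxy-2-(hydroxymethyl)-4-[(Z)-6-methylhepta-2,5-dien-2-yl]cyclopentyl]-4-methylcyclopent-2-en-1-one
Conditions: DDQ, CH2Cl2/pH 7 buffer, 0 °C
Reagents that add atoms: none
Why: Oxidative PMB cleavage in wet, buffered medium (water prevents anisylidene acetal formation with the neighbouring tertiary OH) is near neutral and should leave the enone and the skipped diene intact.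

Step 16
Reactants: 27 (4R,5S)-5-[(1S,2R,4S)-2-hydroxy-2-(hydroxymethyl)-4-[(Z)-6-methylhepta-2,5-dien-2-yl]cyclopentyl]-4-methylcyclopent-2-en-1-one
Product: 28 [(1R,2S,4S)-1-hydroxy-4-[(Z)-6-methylhepta-2,5-dien-2-yl]-2-[(1S,5R)-5-methyl-2-oxocyclopent-3-en-1-yl]cyclopentyl]methyl acetate
Conditions: Ac2O (1.2 equiv), pyridine, CH2Cl2, 0 °C
Reagents that add atoms: acetic anhydride, CC(=O)OC(C)=O
Why: The primary alcohol should be acetylated selectively over the tertiary one, and the short exposure to pyridine at 0 °C is intended to be too mild to epimerise C1'.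

**Compound list**

1 | but-2-yn-1-ol | CC#CCO | starting material
2 | sodium 2,2-bis(2-methoxyethoxy)-3-methyl-2,5-dihydro-1,2-oxaluminol-2-uide (cyclic alkenylalanate) | [Na+].CC1=CCO[Al-]1(OCCOC)OCCOC | intermediate
3 | (Z)-3-iodobut-2-en-1-ol | I/C(C)=C\CO | intermediate
4 | (Z)-1-bromo-3-iodobut-2-ene | I/C(C)=C\CBr | intermediate
5 | (Z)-2-iodo-6-methylhepta-2,5-diene | I/C(C)=C\CC=C(C)C | intermediate
6 | 5,6-dihydro-2H-pyran-2-one | O=C1C=CCCO1 | starting material
7 | [(E)-6-methylhepta-2,5-dien-2-yl]lithium (geometry of 5 retained) | [Li]/C(C)=C\CC=C(C)C | intermediate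
8 | lithium trimethoxy[(E)-6-methylhepta-2,5-dien-2-yl]borate | [Li+].CO[B-](OC)(OC)/C(C)=C\CC=C(C)C | intermediate
9 | (S)-4-[(Z)-6-methylhepta-2,5-dien-2-yl]oxan-2-one | O=C1C[C@@H](/C(C)=C\CC=C(C)C)CCO1 | intermediate
10 | tributyl(iodomethyl)stannane | CCCC[Sn](CCCC)(CCCC)CI | starting material
11 | (4-methoxyphenyl)methanol | COc1ccc(CO)cc1 | starting material
12 | tributyl{[(4-methoxybenzyl)oxy]methyl}stannane | CCCC[Sn](CCCC)(CCCC)COCc1ccc(OC)cc1 | intermediate
13 | {[(4-methoxybenzyl)oxy]methyl}lithium | [Li]COCc1ccc(OC)cc1 | intermediate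
14 | (S)-6-hydroxy-1-[(4-methoxybenzyl)oxy]-4-[(Z)-6-methylhepta-2,5-dien-2-yl]hexan-2-one | COc1ccc(COCC(=O)C[C@@H](/C(C)=C\CC=C(C)C)CCO)cc1 | intermediate
15 | (S)-6-[(4-methoxybenzyl)oxy]-3-[(Z)-6-methylhepta-2,5-dien-2-yl]-5-oxohexanal | COc1ccc(COCC(=O)C[C@@H](/C(C)=C\CC=C(C)C)CC=O)cc1 | intermediate
16 | 2-(diethoxyphosphoryl)acetic acid | CCOP(=O)(CC(=O)O)OCC | starting material
17 | (E)-but-2-en-1-ol | C/C=C/CO | starting material
18 | (E)-but-2-en-1-yl 2-(diethoxyphosphoryl)acetate | CCOP(=O)(CC(=O)OC/C=C/C)OCC | intermediate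
19 | (E)-but-2-en-1-yl (2E,5S)-8-[(4-methoxybenzyl)oxy]-5-[(Z)-6-methylhepta-2,5-dien-2-yl]-7-oxooct-2-enoate | COc1ccc(COCC(=O)C[C@@H](/C(C)=C\CC=C(C)C)C/C=C/C(=O)OC/C=C/C)cc1 | intermediate
20 | (E)-but-2-en-1-yl 2-[(1S,2R,4S)-2-hydroxy-2-{[(4-methoxybenzyl)oxy]methyl}-4-[(Z)-6-methylhepta-2,5-dien-2-yl]cyclopentyl]acetate | COc1ccc(COC[C@@]2(O)C[C@@H](/C(C)=C\CC=C(C)C)C[C@H]2CC(=O)OC/C=C/C)cc1 | intermediate
21 | (E)-O-crotyl O-trimethylsilyl ketene acetal of 20 with the tertiary alcohol as trimethylsilyl ether | COc1ccc(COC[C@@]2(O[Si](C)(C)C)C[C@@H](/C(C)=C\CC=C(C)C)C[C@H]2/C=C(/O[Si](C)(C)C)OC/C=C/C)cc1 | intermediate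
22 | trimethylsilyl (2S,3R)-2-[(1S,2R,4S)-2-{[(4-methoxybenzyl)oxy]methyl}-4-[(Z)-6-methylhepta-2,5-dien-2-yl]-2-[(trimethylsilyl)oxy]cyclopentyl]-3-methylpent-4-enoate | COc1ccc(COC[C@@]2(O[Si](C)(C)C)C[C@@H](/C(C)=C\CC=C(C)C)C[C@H]2[C@@H](C(=O)O[Si](C)(C)C)[C@H](C)C=C)cc1 | intermediate
23 | (2S,3R)-2-[(1S,2R,4S)-2-hydroxy-2-{[(4-methoxybenzyl)oxy]methyl}-4-[(Z)-6-methylhepta-2,5-dien-2-yl]cyclopentyl]-3-methylpent-4-enoic acid | COc1ccc(COC[C@@]2(O)C[C@@H](/C(C)=C\CC=C(C)C)C[C@H]2[C@@H](C(=O)O)[C@H](C)C=C)cc1 | intermediate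
24 | (2S,3R)-2-[(1S,2R,4S)-2-hydroxy-2-{[(4-methoxybenzyl)oxy]methyl}-4-[(Z)-6-methylhepta-2,5-dien-2-yl]cyclopentyl]-N-methoxy-N,3-dimethylpent-4-enamide | COc1ccc(COC[C@@]2(O)C[C@@H](/C(C)=C\CC=C(C)C)C[C@H]2[C@@H](C(=O)N(C)OC)[C@H](C)C=C)cc1 | intermediate
25 | (4S,5R)-4-[(1S,2R,4S)-2-hydroxy-2-{[(4-methoxybenzyl)oxy]methyl}-4-[(Z)-6-methylhepta-2,5-dien-2-yl]cyclopentyl]-5-methylhepta-1,6-dien-3-one | COc1ccc(COC[C@@]2(O)C[C@@H](/C(C)=C\CC=C(C)C)C[C@H]2[C@@H](C(=O)C=C)[C@H](C)C=C)cc1 | intermediate
26 | (4R,5S)-5-[(1S,2R,4S)-2-hydroxy-2-{[(4-methoxybenzyl)oxy]methyl}-4-[(Z)-6-methylhepta-2,5-dien-2-yl]cyclopentyl]-4-methylcyclopent-2-en-1-one | COc1ccc(COC[C@@]2(O)C[C@@H](/C(C)=C\CC=C(C)C)C[C@H]2[C@H]2C(=O)C=C[C@H]2C)cc1 | intermediate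
27 | (4R,5S)-5-[(1S,2R,4S)-2-hydroxy-2-(hydroxymethyl)-4-[(Z)-6-methylhepta-2,5-dien-2-yl]cyclopentyl]-4-methylcyclopent-2-en-1-one | OC[C@@]1(O)C[C@@H](/C(C)=C\CC=C(C)C)C[C@H]1[C@H]1C(=O)C=C[C@H]1C | intermediate
28 | [(1R,2S,4S)-1-hydroxy-4-[(Z)-6-methylhepta-2,5-dien-2-yl]-2-[(1S,5R)-5-methyl-2-oxocyclopent-3-en-1-yl]cyclopentyl]methyl acetate | CC(=O)OC[C@@]1(O)C[C@@H](/C(C)=C\CC=C(C)C)C[C@H]1[C@H]1C(=O)C=C[C@H]1C | target

Total step count: 16. Longest linear sequence: 14 steps (steps 1–4, 6, 7, 9–16).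

**Steps most likely to fail**

Risk 1, step 10 (key step). The samarium ketyl may take up a second electron and lose the α-alkoxy group (reductive C–O cleavage to a methyl ketone) before it cyclises, and the 1,3-induction from C4 may be incomplete. The fallback closes the same C1–C2 bond by reducing the other π-system. Compound 19 is electrolysed at constant current (divided cell, lead or glassy-carbon cathode, Et4NOTs, MeCN, diethyl malonate as proton donor), so that the enoate, not the ketone, is reduced and its β-carbon radical anion attacks the intact carbonyl (electroreductive cyclisation). No free ketyl is formed, which removes the C–O cleavage path. The fallback sets out from 19 and comes back at 20; new compounds: none F0.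

Risk 2, step 11. C2 may not discriminate the two faces well enough in the chair transition state, or the ketene acetal geometry may erode, which would give C1'/C5' diastereomers. The fallback replaces substrate control by reagent control. Compound 20 is silylated at the tertiary alcohol (TMS-imidazole, CH2Cl2) to the trimethylsilyl ether F3. F3 is enolised with the C2-symmetric 2-bromo-4,5-diphenyl-1,3-ditosyl-1,3,2-diazaborolidine and Et3N (toluene/hexane, −78 °C) to the chiral boron ketene acetal F4. F4 rearranges between −20 and 4 °C with the controller fixing the enolate face (enantioselective boron ester-enolate Claisen rearrangement; the controller enantiomer is chosen to reinforce the desired sense). Acidic work-up removes boron and silicon and returns the route at acid 23.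

Risk 3, step 4. The α-branched alkenylborate may transmetalate slowly and protodeboronate, or olefin geometry and enantioselectivity may be lost on rhodium. The fallback uses auxiliary control with copper. The alkenyllithium 7 (from 5) is converted with MgBr2·OEt2 and CuBr·SMe2 (THF, −78 °C) into the alkenylcopper reagent. This is added to (R)-4-benzyl-3-[(E)-5-{[tert-butyl(dimethyl)silyl]oxy}pent-2-enoyl]-1,3-oxazolidin-2-one F1, made separately by N-acylation of commercial (R)-4-benzyloxazolidin-2-one. Attack anti to the benzyl group of the chelated syn-s-cis imide should give the conjugate adduct F2. TBAF (THF, 0 °C) then frees the primary alkoxide, which lactonises with loss of the auxiliary and returns the route at lactone 9.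

**Further compounds**

F1 | step 4 | (R)-4-benzyl-3-[(E)-5-{[tert-butyl(dimethyl)silyl]oxy}pent-2-enoyl]-1,3-oxazolidin-2-one | O=C1OC[C@@H](Cc2ccccc2)N1C(=O)/C=C/CCO[Si](C)(C)C(C)(C)C
F2 | step 4 | (R)-4-benzyl-3-[(S)-5-{[tert-butyl(dimethyl)silyl]oxy}-3-[(Z)-6-methylhepta-2,5-dien-2-yl]pentanoyl]-1,3-oxazolidin-2-one | O=C1OC[C@@H](Cc2ccccc2)N1C(=O)C[C@@H](/C(C)=C\CC=C(C)C)CCO[Si](C)(C)C(C)(C)C
F0 | step 10 | none | none
F3 | step 11 | (E)-but-2-en-1-yl 2-[(1S,2R,4S)-2-{[(4-methoxybenzyl)oxy]methyl}-4-[(Z)-6-methylhepta-2,5-dien-2-yl]-2-[(trimethylsilyl)oxy]cyclopentyl]acetate | COc1ccc(COC[C@@]2(O[Si](C)(C)C)C[C@@H](/C(C)=C\CC=C(C)C)C[C@H]2CC(=O)OC/C=C/C)cc1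
F4 | step 11 | (E)-O-crotyl O-[(4S,5S)-4,5-diphenyl-1,3-ditosyl-1,3,2-diazaborolidin-2-yl] ketene acetal of F3 | COc1ccc(COC[C@@]2(O[Si](C)(C)C)C[C@@H](/C(C)=C\CC=C(C)C)C[C@H]2/C=C(/OB3N(S(=O)(=O)c4ccc(C)cc4)[C@@H](c4ccccc4)[C@H](c4ccccc4)N3S(=O)(=O)c3ccc(C)cc3)OC/C=C/C)cc1
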